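The bicyclo[5.3.0]decane core is cut at C5–C1 and C6–C7 (daucane numbering), the bonds that join the two-carbon unit C5–C6 to the five-carbon chain C7–C8=C9–C10–C1 of the seven-membered ring. That chain is a ring-opened vinylcyclopropane, so a rhodium-catalysed (5+2) cycloaddition of a cis-2-isopropenylcyclopropane, tethered through its quaternary carbon C1 by C2–C4 to an (E)-alkenylboronate, should form both bonds and close both rings in one operation, driven by release of ring strain; the cyclopropane stores the C1 configuration and the alkene geometry sets C5 and C6. The precursor is an open-chain, silyl-protected diol with the cyclopropane at one end and the alkenylboronate at the other.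

Key step: step 8

Remark: atoms carry daucane numbers throughout. Five-membered ring: C1 (quaternary, methyl), C2 (CHOH), C3, C4 (isopropyl carbinol), C5 (ring-fusion CH). Seven-membered ring: C1, C5, C6 (ester carbinol), C7, C8 (methyl)=C9, C10. α/β refer to the flat drawing with the C1 methyl β. Compounds 1, 2, 5, 7, 10, 12, 14 and 18 are assumed to be commercial.

**Step 1**
Reactants: 1 methacrolein (2-methylprop-2-enal); 2 ethyl 2-[bis(2,2,2-trifluoroethoxy)phosphoryl]propanoate
Product: 3 ethyl (2Z)-2,4-dimethylpenta-2,4-dienoate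
Conditions: KN(SiMe3)2, 18-crown-6, THF, −78 °C
Reagents that add atoms: none
Why: Still–Gennari variant of the Horner–Wadsworth–Emmons olefination, in which fast elimination from the kinetic adduct of the trifluoroethyl phosphonate should give the (Z)-trisubstituted ester and so place the future C2 carbon cis to the isopropenyl group.

**Step 2**
Reactants: 3 ethyl (2Z)-2,4-dimethylpenta-2,4-dienoate
Product: 4 (2Z)-2,4-dimethylpenta-2,4-dien-1-ol
Conditions: iBu2AlH (2.2 equiv), CH2Cl2, −78 °C; aqueous potassium sodium tartrate
Reagents that add atoms: none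
Why: 1,2-reduction of the conjugated ester by the aluminium hydride should give the allylic alcohol without touching the diene or its (Z) geometry.

**Step 3**
Reactants: 4 (2Z)-2,4-dimethylpenta-2,4-dien-1-ol; 5 diiodomethane
Product: 6 [(1R,2R)-1-methyl-2-(prop-1-en-2-yl)cyclopropyl]methanol
Conditions: Et2Zn, DME (gives Zn(CH2I)2·DME), (4S,5S)-2-butyl-N,N,N',N'-tetramethyl-1,3,2-dioxaborolane-4,5-dicarboxamide (1.2 equiv), CH2Cl2, −10 °C to rt
Reagents that add atoms: none
Why: dioxaborolane-mediated asymmetric Simmons–Smith cyclopropanation, in which the zinc alkoxide bound to the chiral boronate delivers methylene only to the allylic double bond, stereospecifically (the (Z) geometry becomes the cis relation of hydroxymethyl and isopropenyl) and to the face fixed by the (4S,5S) ligand, which sets C1 and C9.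

**Step 4**
Reactants: 6 [(1R,2R)-1-methyl-2-(prop-1-en-2-yl)cyclopropyl]methanol; 7 3-methylbutan-2-one
Product: 9 (1S)-1-hydroxy-4-methyl-1-[(1R,2R)-1-methyl-2-(prop-1-en-2-yl)cyclopropyl]pentan-3-one, via cyclopropanecarbaldehyde 8 (not isolated)
Conditions: (COCl)2, DMSO, Et3N, CH2Cl2, −78 °C; cold (0 °C) extractive work-up, solution used at once; LiN(iPr)2/7, THF, −78 °C; AcOH
Reagents that add atoms: none
Why: Swern oxidation gives aldehyde 8, kept cold and in solution because a cis-2-vinylcyclopropanecarbaldehyde can open by retro-Claisen rearrangement to an achiral dihydrooxepine, and the kinetic lithium enolate of 7 then adds in an aldol reaction to the bisected s-trans conformer from the side of the ring CH2, away from the cis isopropenyl group (Felkin-type 1,2-induction), which should set C2 as (S).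

**Step 5**
Reactants: 9 (1S)-1-hydroxy-4-methyl-1-[(1R,2R)-1-methyl-2-(prop-1-en-2-yl)cyclopropyl]pentan-3-one; 10 ethynylmagnesium bromide
Product: 11 (3R,5S)-3-ethynyl-2-methyl-5-[(1R,2R)-1-methyl-2-(prop-1-en-2-yl)cyclopropyl]pentane-3,5-diol
Conditions: 10 (4 equiv), THF/CH2Cl2, −78 to −30 °C; aqueous NH4Cl
Reagents that add atoms: none
Why: Grignard addition under 1,3-chelation control, in which the bromomagnesium alkoxide formed by the first equivalent chelates the ketone in a six-membered half-chair and axial attack of the small acetylide on its less hindered face should give the 1,3-anti diol (alkyne in the chain), that is the C4 configuration of the target.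

**Step 6**
Reactants: 11 (3R,5S)-3-ethynyl-2-methyl-5-[(1R,2R)-1-methyl-2-(prop-1-en-2-yl)cyclopropyl]pentane-3,5-diol; 12 tert-butyldimethylsilyl chloride
Product: 13 (3R,5S)-5-[(tert-butyldimethylsilyl)oxy]-3-ethynyl-2-methyl-5-[(1R,2R)-1-methyl-2-(prop-1-en-2-yl)cyclopropyl]pentan-3-ol
Conditions: imidazole, DMAP (cat.), DMF, 35 °C
Reagents that add atoms: none
Why: silyl ether formation should occur only at the secondary C2 hydroxyl, the tertiary propargylic hydroxyl being too hindered for the chlorosilane.

**Step 7**
Reactants: 13 (3R,5S)-5-[(tert-butyldimethylsilyl)oxy]-3-ethynyl-2-methyl-5-[(1R,2R)-1-methyl-2-(prop-1-en-2-yl)cyclopropyl]pentan-3-ol; 14 bis(pinacolato)diboron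
Product: 15 (1E,3R,5S)-5-[(tert-butyldimethylsilyl)oxy]-5-[(1R,2R)-1-methyl-2-(prop-1-en-2-yl)cyclopropyl]-3-(propan-2-yl)-1-(4,4,5,5-tetramethyl-1,3,2-dioxaborolan-2-yl)pent-1-en-3-ol
Conditions: CuCl (5 mol %), NaOtBu (10 mol %), Xantphos (5 mol %), MeOH (2 equiv), THF, rt
Reagents that add atoms: none
Why: copper-catalysed hydroboration of the terminal alkyne (syn borylcupration with boron at the terminal carbon, then protonation by methanol) should give the (E)-alkenylboronate and leave the tertiary alcohol and the isopropenyl group untouched.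

**Step 8**
Reactants: 15 (1E,3R,5S)-5-[(tert-butyldimethylsilyl)oxy]-5-[(1R,2R)-1-methyl-2-(prop-1-en-2-yl)cyclopropyl]-3-(propan-2-yl)-1-(4,4,5,5-tetramethyl-1,3,2-dioxaborolan-2-yl)pent-1-en-3-ol
Product: 16 2α-[(tert-butyldimethylsilyl)oxy]-6α-(4,4,5,5-tetramethyl-1,3,2-dioxaborolan-2-yl)dauc-8-en-4β-ol (trans-fused, 1β-methyl, 5α-H)
Conditions: [Rh(CO)2Cl]2 (5 mol %), toluene, 90 °C
Reagents that add atoms: none
Why: Proposed new method: monovalent rhodium, bound to the isopropenyl group and to the tethered alkene, should insert with retention into the strained and most substituted cyclopropane bond C1–C9 to give a trivalent rhodium species that is a tertiary alkyl at C1 and a π-allyl over C9–C8–C7; syn insertion of the (E)-alkenylboronate into the Rh–C1 bond then forms C5–C1 and closes the five-membered ring (5-exo carbometalation), and reductive elimination between C6 and the allyl terminus C7 forms C6–C7 and closes the seven-membered ring with the C8=C9 double bond in place. The closest known reaction type is the rhodium-catalysed intramolecular (5+2) cycloaddition of vinylcyclopropanes with tethered alkenes or alkynes, including the variant in which the ene tether sits on the ring carbon cis to the vinyl group; what has not been shown is the cleavage of a bond to a fully substituted ring carbon and an internal alkenylboronate as the two-carbon partner. C1 keeps the configuration stored in the cyclopropane because C5 takes the place of C9, and C5 and C6 arise together by suprafacial addition across the (E) double bond, which puts H-5 and boron cis. The π-face is expected to be set by the C4 carbinol: the boron-bearing carbon C6 must swing to the side of the hydroxyl group, away from the isopropyl group, which places C6 trans to C10 (trans ring fusion) and boron α. The step needs cleavage of C1–C9 instead of the less hindered C9–C10 bond (which would lead to a bridged bicyclo[4.3.1]decene), closure at C7 instead of C9, and reductive elimination instead of β-hydride loss; the three-atom tether, which lets the alkene reach rhodium only when the metal sits on C1, the cis arrangement of isopropenyl group and tether, which gives the allyl geometry that closes to the (Z)-cycloheptene, and the α-boryl stabilisation of the alkylrhodium should secure them.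

**Step 9**
Reactants: 16 2α-[(tert-butyldimethylsilyl)oxy]-6α-(4,4,5,5-tetramethyl-1,3,2-dioxaborolan-2-yl)dauc-8-en-4β-ol
Product: 17 2α-[(tert-butyldimethylsilyl)oxy]dauc-8-ene-4β,6α-diol
Conditions: 30% H2O2, aqueous NaOH, THF, 0 °C to rt
Reagents that add atoms: hydrogen peroxide, OO
Why: oxidation of the secondary alkylboronate proceeds by 1,2-migration of carbon from boron to oxygen with retention, so the C6 hydroxyl should appear α, cis to H-5.

**Step 10**
Reactants: 17 2α-[(tert-butyldimethylsilyl)oxy]dauc-8-ene-4β,6α-diol; 18 4-[(tert-butyldimethylsilyl)oxy]benzoic acid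
Product: 19 2α-[(tert-butyldimethylsilyl)oxy]-4β-hydroxydauc-8-en-6α-yl 4-[(tert-butyldimethylsilyl)oxy]benzoate
Conditions: DCC, DMAP, CH2Cl2, rt to 40 °C
Reagents that add atoms: none
Why: Steglich esterification should acylate the C6 hydroxyl alone, since it is the only free secondary alcohol (C2 is silylated and the tertiary C4 hydroxyl does not acylate under these conditions).

**Step 11**
Reactants: 19 2α-[(tert-butyldimethylsilyl)oxy]-4β-hydroxydauc-8-en-6α-yl 4-[(tert-butyldimethylsilyl)oxy]benzoate
Product: 20 2α,4β-dihydroxydauc-8-en-6α-yl 4-hydroxybenzoate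
Conditions: Bu4NF (3 equiv), AcOH (3 equiv), THF, 0 °C to rt
Reagents that add atoms: none
Why: fluoride-induced desilylation should remove the aryl and the secondary alkyl silyl ether in one operation, the acetic acid buffer guarding the benzoate against hydrolysis or migration.

**Compound list**

1 | methacrolein (2-methylprop-2-enal) | C=C(C)C=O | starting material
2 | ethyl 2-[bis(2,2,2-trifluoroethoxy)phosphoryl]propanoate | CCOC(=O)C(C)P(=O)(OCC(F)(F)F)OCC(F)(F)F | starting material
3 | ethyl (2Z)-2,4-dimethylpenta-2,4-dienoate | CCOC(=O)/C(C)=C\C(C)=C | intermediate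
4 | (2Z)-2,4-dimethylpenta-2,4-dien-1-ol | OC/C(C)=C\C(C)=C | intermediate
5 | diiodomethane | ICI | starting material
6 | [(1R,2R)-1-methyl-2-(prop-1-en-2-yl)cyclopropyl]methanol (hydroxymethyl cis to isopropenyl) | C=C(C)[C@H]1C[C@@]1(C)CO | intermediate
7 | 3-methylbutan-2-one | CC(=O)C(C)C | starting material
8 | (1R,2R)-1-methyl-2-(prop-1-en-2-yl)cyclopropane-1-carbaldehyde | C=C(C)[C@H]1C[C@@]1(C)C=O | intermediate
9 | (1S)-1-hydroxy-4-methyl-1-[(1R,2R)-1-methyl-2-(prop-1-en-2-yl)cyclopropyl]pentan-3-one | C=C(C)[C@H]1C[C@@]1(C)[C@@H](O)CC(=O)C(C)C | intermediate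
10 | ethynylmagnesium bromide | C#C[Mg]Br | starting material
11 | (3R,5S)-3-ethynyl-2-methyl-5-[(1R,2R)-1-methyl-2-(prop-1-en-2-yl)cyclopropyl]pentane-3,5-diol | C=C(C)[C@H]1C[C@@]1(C)[C@@H](O)C[C@@](O)(C(C)C)C#C | intermediate
12 | tert-butyldimethylsilyl chloride | CC(C)(C)[Si](C)(C)Cl | starting material
13 | (3R,5S)-5-[(tert-butyldimethylsilyl)oxy]-3-ethynyl-2-methyl-5-[(1R,2R)-1-methyl-2-(prop-1-en-2-yl)cyclopropyl]pentan-3-ol | C=C(C)[C@H]1C[C@@]1(C)[C@@H](O[Si](C)(C)C(C)(C)C)C[C@@](O)(C(C)C)C#C | intermediate
14 | bis(pinacolato)diboron | CC1(C)OB(OC1(C)C)B1OC(C)(C)C(C)(C)O1 | starting material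
15 | (1E,3R,5S)-5-[(tert-butyldimethylsilyl)oxy]-5-[(1R,2R)-1-methyl-2-(prop-1-en-2-yl)cyclopropyl]-3-(propan-2-yl)-1-(4,4,5,5-tetramethyl-1,3,2-dioxaborolan-2-yl)pent-1-en-3-ol | C=C(C)[C@H]1C[C@@]1(C)[C@@H](O[Si](C)(C)C(C)(C)C)C[C@@](O)(C(C)C)/C=C/B1OC(C)(C)C(C)(C)O1 | intermediate
16 | 2α-[(tert-butyldimethylsilyl)oxy]-6α-(4,4,5,5-tetramethyl-1,3,2-dioxaborolan-2-yl)dauc-8-en-4β-ol | CC1=CC[C@]2(C)[C@@H]([C@@H](B3OC(C)(C)C(C)(C)O3)C1)[C@](O)(C(C)C)C[C@@H]2O[Si](C)(C)C(C)(C)C | intermediate
17 | 2α-[(tert-butyldimethylsilyl)oxy]dauc-8-ene-4β,6α-diol | CC1=CC[C@]2(C)[C@@H]([C@@H](O)C1)[C@](O)(C(C)C)C[C@@H]2O[Si](C)(C)C(C)(C)C | intermediate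
18 | 4-[(tert-butyldimethylsilyl)oxy]benzoic acid | CC(C)(C)[Si](C)(C)Oc1ccc(cc1)C(=O)O | starting material
19 | 2α-[(tert-butyldimethylsilyl)oxy]-4β-hydroxydauc-8-en-6α-yl 4-[(tert-butyldimethylsilyl)oxy]benzoate | CC1=CC[C@]2(C)[C@@H]([C@@H](OC(=O)c3ccc(O[Si](C)(C)C(C)(C)C)cc3)C1)[C@](O)(C(C)C)C[C@@H]2O[Si](C)(C)C(C)(C)C | intermediate
20 | 2α,4β-dihydroxydauc-8-en-6α-yl 4-hydroxybenzoate | CC1=CC[C@]2(C)[C@@H]([C@@H](OC(=O)c3ccc(O)cc3)C1)[C@](O)(C(C)C)C[C@@H]2O | target

Total step count: 11. Longest linear sequence: 11 steps (1 to 20 through 3, 4, 6, 9, 11, 13, 15, 16, 17 and 19).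

**Steps most likely to fail**

Step 8 (proposed new method). Rhodium may insert into the less hindered distal bond C9–C10 instead of the fully substituted bond C1–C9. The internal alkenylboronate may fail to insert, or the alkylrhodium may lose β-hydride. The alkene may also react on the wrong π-face and give the cis-fused isomer. The fallback uses only known chemistry (conjugate addition and aldol trapping, Grignard addition, ring-closing metathesis) and gives up the cyclopropane. It sets out from silyl chloride 12 and comes back to the route at diol 17. Commercial (4S)-4-hydroxycyclopent-2-en-1-one is silylated with 12 (imidazole, DMF) to (4S)-4-[(tert-butyldimethylsilyl)oxy]cyclopent-2-en-1-one F1. Copper-mediated conjugate addition of allylmagnesium bromide (CuBr·SMe2, Me3SiCl, THF, −78 °C), anti to the silyloxy group, should give the trans silyl enol ether F2. Saegusa oxidation (Pd(OAc)2, MeCN) returns the enone as (4S)-3-allyl-4-[(tert-butyldimethylsilyl)oxy]cyclopent-2-en-1-one F3. Conjugate addition of Me2CuLi, again anti to the silyloxy group, should set the quaternary C1 with methyl trans and allyl cis to the silyloxy group. The enolate is trapped at −78 °C with 3-methylbut-3-enal F4, made just before use from commercial 3-methylbut-3-en-1-ol with Dess–Martin periodinane. A Zimmerman–Traxler chair with attack anti to the allyl and silyloxy groups should give the anti aldol, hydroxy ketone F5. Isopropylmagnesium chloride with CeCl3 should add to the C4 ketone from the face opposite the C5 side chain to give triene diol F6. Ring-closing metathesis (second-generation Grubbs catalyst, CH2Cl2, 40 °C) then closes the C8=C9 bond and gives 17.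

Step 4. Aldehyde 8 may rearrange by the retro-Claisen path to the achiral dihydrooxepine before the aldol, which would erode the enantiomeric purity, or the enolate may add with poor facial selectivity. The fallback avoids a free aldehyde and sets C2 by reagent control. It sets out from alcohol 6 and comes back at ketone 9. Oxidation of 6 with TEMPO, NaOCl and NaClO2, in which the aldehyde is consumed as it forms, gives (1R,2R)-1-methyl-2-(prop-1-en-2-yl)cyclopropane-1-carboxylic acid F7. Activation with carbonyldiimidazole and reaction with Mg(O2CCH2CO2Et)2 gives β-keto ester F8. An NADPH-dependent ketoreductase chosen for (S) delivery should reduce it to β-hydroxy ester F9. MeNH(OMe)·HCl with isopropylmagnesium chloride converts the ester into Weinreb amide F10, and further isopropylmagnesium chloride gives 9.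

Step 5. The magnesium chelate may be too loose for good 1,3-induction, which would give a mixture of C4 epimers, or the magnesium aldolate may enolise or fragment by retro-aldol reaction. The fallback changes the control element from the chelate to an open, dipole-controlled transition state. It sets out from 9 and comes back at 13, without passing through 11. Ketone 9 is silylated first (tert-butyldimethylsilyl triflate, 2,6-lutidine, CH2Cl2, −78 °C) to silyl ether ketone F11, which can neither chelate nor undergo retro-aldol cleavage. The organocerium reagent made from 10 and CeCl3 (THF, −78 °C) then adds to the ketone. The 1,3-anti polar model, with the nucleophile anti to the β-silyloxy group in the dipole-minimised conformer, predicts the same C4 configuration, so 13 should form directly.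

**Further compounds**

F1 | step 8 | (4S)-4-[(tert-butyldimethylsilyl)oxy]cyclopent-2-en-1-one | O=C1C=C[C@@H](O[Si](C)(C)C(C)(C)C)C1
F2 | step 8 | trans-3-allyl-4-[(tert-butyldimethylsilyl)oxy]-1-[(trimethylsilyl)oxy]cyclopent-1-ene | C=CC[C@H]1C=C(O[Si](C)(C)C)C[C@@H]1O[Si](C)(C)C(C)(C)C
F3 | step 8 | (4S)-3-allyl-4-[(tert-butyldimethylsilyl)oxy]cyclopent-2-en-1-one | C=CCC1=CC(=O)C[C@@H]1O[Si](C)(C)C(C)(C)C
F4 | step 8 | 3-methylbut-3-enal | C=C(C)CC=O
F5 | step 8 | 3-allyl-4-[(tert-butyldimethylsilyl)oxy]-2-(1-hydroxy-3-methylbut-3-en-1-yl)-3-methylcyclopentan-1-one (anti aldol) | C=C(C)C[C@H](O)[C@H]1C(=O)C[C@H](O[Si](C)(C)C(C)(C)C)[C@]1(C)CC=C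
F6 | step 8 | 3-allyl-4-[(tert-butyldimethylsilyl)oxy]-2-(1-hydroxy-3-methylbut-3-en-1-yl)-3-methyl-1-(propan-2-yl)cyclopentan-1-ol | C=C(C)C[C@H](O)[C@H]1[C@](O)(C(C)C)C[C@H](O[Si](C)(C)C(C)(C)C)[C@]1(C)CC=C
F7 | step 4 | (1R,2R)-1-methyl-2-(prop-1-en-2-yl)cyclopropane-1-carboxylic acid | C=C(C)[C@H]1C[C@@]1(C)C(=O)O
F8 | step 4 | ethyl 3-[(1R,2R)-1-methyl-2-(prop-1-en-2-yl)cyclopropyl]-3-oxopropanoate | C=C(C)[C@H]1C[C@@]1(C)C(=O)CC(=O)OCC
F9 | step 4 | ethyl (3S)-3-hydroxy-3-[(1R,2R)-1-methyl-2-(prop-1-en-2-yl)cyclopropyl]propanoate | C=C(C)[C@H]1C[C@@]1(C)[C@@H](O)CC(=O)OCC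
F10 | step 4 | (3S)-3-hydroxy-N-methoxy-N-methyl-3-[(1R,2R)-1-methyl-2-(prop-1-en-2-yl)cyclopropyl]propanamide | C=C(C)[C@H]1C[C@@]1(C)[C@@H](O)CC(=O)N(C)OC
F11 | step 5 | (1S)-1-[(tert-butyldimethylsilyl)oxy]-4-methyl-1-[(1R,2R)-1-methyl-2-(prop-1-en-2-yl)cyclopropyl]pentan-3-one | C=C(C)[C@H]1C[C@@]1(C)[C@@H](O[Si](C)(C)C(C)(C)C)CC(=O)C(C)C
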